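The target is cut at the two aryl–CH2 bonds on C3 and C5 of the central phloroglucinol ring. Each methylene sits on C3 of one of two identical 4-hydroxy-2-pyrone rings. C3 and C5 are equivalent sites between the ring oxygens and carry the same arm, so one double Negishi coupling installs both arms at once. The ring carbons act as electrophiles (C–Br) and the pyronylmethyl carbon acts as the nucleophile (C–Zn), so the halogens alone fix the number and position of the arms. The coupling precursor is the tri-O-benzyl 3,5-dibromo derivative of (R)-2-methylbutanoylphloroglucinol. Its partner is a (4-benzyloxy-2-pyron-3-yl)methylzinc chloride. Hydrogenolysis of all five benzyl ethers finishes the synthesis.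

Key step: step 11

Remark: the only stereocentre, C2 of the 2-methylbutanoyl chain, is (R) in the target and is bought in with the acid; no later step makes, breaks or deprotonates this centre, and its integrity should be checked once at the coupling precursor.

Step 1
Reactants: 1 (R)-2-methylbutanoic acid; 2 phloroglucinol (anhydrous)
Product: 4 (R)-2-methyl-1-(2,4,6-trihydroxyphenyl)butan-1-one, via (R)-2-methylbutanoyl chloride 3 (not isolated)
Conditions: 1, (COCl)2 (1.05 equiv), cat. DMF, CH2Cl2, 0 °C → rt; then 2, AlCl3 (4 equiv), PhNO2/CH2Cl2, 0 → 40 °C; ice/1 M HCl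
Reagents that add atoms: oxalyl chloride, O=C(Cl)C(Cl)=O (gives the Cl of 3; nothing from it stays in 4)
Why: Friedel–Crafts acylation, in which activated 3 attacks one of three equivalent CH positions of the very electron-rich ring, the aluminium-chelated ketone is deactivated towards a second acylation, and the (R)-centre is carried over from 1 because neither the DMF-catalysed chloride formation nor the base-free acylation at or below 40 °C offers a significant ketene or enol pathway.

Step 2
Reactants: 4 (R)-2-methyl-1-(2,4,6-trihydroxyphenyl)butan-1-one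
Product: 5 (R)-1-(3,5-dibromo-2,4,6-trihydroxyphenyl)-2-methylbutan-1-one
Conditions: NBS (2.05 equiv), MeCN, −20 → 0 °C, dark
Reagents that add atoms: N-bromosuccinimide, O=C1CCC(=O)N1Br
Why: Electrophilic aromatic bromination, in which C3 and C5 are the only free ring positions and are each activated by three hydroxy groups, so two equivalents of NBS should be consumed on the ring far faster than the ketone can enolise.

Step 3
Reactants: 5 (R)-1-(3,5-dibromo-2,4,6-trihydroxyphenyl)-2-methylbutan-1-one
Product: 6 (R)-1-[2,4,6-tris(benzyloxy)-3,5-dibromophenyl]-2-methylbutan-1-one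
Conditions: BnBr (3.6 equiv), K2CO3 (4.5 equiv), DMF, 25 → 45 °C
Reagents that add atoms: benzyl bromide, BrCc1ccccc1
Why: Williamson ether synthesis, in which C-benzylation would require dearomatisation because every ring carbon is substituted, so the acidic bromophenoxides should react on oxygen, and carbonate is too weak to deprotonate the α-CH of the hindered, out-of-plane aryl ketone.

Step 4
Reactants: 7 3-pentanone
Product: 8 3-(trimethylsilyloxy)pent-2-ene (E/Z mixture)
Conditions: TMSOTf (1.1 equiv), Et3N (1.3 equiv), CH2Cl2, 0 °C; pentane extraction, distillation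
Reagents that add atoms: trimethylsilyl triflate, C[Si](C)(C)OS(=O)(=O)C(F)(F)F
Why: Soft enolisation and O-silylation of a symmetrical ketone, so only one regioisomeric silyl enol ether can form and its alkene geometry is lost in the next step.

Step 5
Reactants: 8 3-(trimethylsilyloxy)pent-2-ene; 9 malonyl dichloride
Product: 10 6-ethyl-4-hydroxy-5-methyl-2H-pyran-2-one
Conditions: Et2O, −78 °C → rt
Reagents that add atoms: none
Why: Known cyclocondensation to 4-hydroxy-2-pyrones (C-acylation of the silyl enol ether by one acid chloride, then O-acylation of the enolised 1,3-diketone by the other), which places the former α-carbon with its methyl at C5 and the former carbonyl carbon with its ethyl at C6.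

Step 6
Reactants: 10 6-ethyl-4-hydroxy-5-methyl-2H-pyran-2-one
Product: 11 4-(benzyloxy)-6-ethyl-5-methyl-2H-pyran-2-one
Conditions: BnOH (1.1 equiv), PPh3 (1.2 equiv), DIAD (1.2 equiv), THF, 0 °C → rt
Reagents that add atoms: benzyl alcohol, OCc1ccccc1
Why: Mitsunobu etherification, in which the acidic vinylogous carboxylic acid OH is a good pronucleophile that reacts at O4 and so avoids the C3-benzylation that accompanies base/benzyl halide alkylation of 4-hydroxy-2-pyrones.

Step 7
Reactants: 11 4-(benzyloxy)-6-ethyl-5-methyl-2H-pyran-2-one
Product: 12 4-(benzyloxy)-3-bromo-6-ethyl-5-methyl-2H-pyran-2-one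
Conditions: NBS (1.05 equiv), MeCN, rt, dark
Reagents that add atoms: N-bromosuccinimide, O=C1CCC(=O)N1Br
Why: Electrophilic bromination at the enol ether carbon C3, the only unsubstituted ring position, under ionic conditions that leave the benzylic and allylic C–H bonds alone.

Step 8
Reactants: 12 4-(benzyloxy)-3-bromo-6-ethyl-5-methyl-2H-pyran-2-one; 13 (tributylstannyl)methanol
Product: 14 4-(benzyloxy)-6-ethyl-3-(hydroxymethyl)-5-methyl-2H-pyran-2-one
Conditions: 13 (1.3 equiv), Pd(PPh3)4 (5 mol %), 1,4-dioxane, 95 °C
Reagents that add atoms: none
Why: Migita–Kosugi–Stille hydroxymethylation, in which the α-oxygenated CH2OH group is transferred from tin in preference to butyl, 3-bromo-2-pyrones are established partners in neutral Pd(0) couplings, and no base is present that could open the lactone.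

Step 9
Reactants: 14 4-(benzyloxy)-6-ethyl-3-(hydroxymethyl)-5-methyl-2H-pyran-2-one
Product: 16 4-(benzyloxy)-3-(chloromethyl)-6-ethyl-5-methyl-2H-pyran-2-one, via pyronylmethyl mesylate 15 (not isolated)
Conditions: MsCl (1.2 equiv), Et3N (1.5 equiv), LiCl (3 equiv), THF, 0 °C → rt; aqueous work-up, used at once
Reagents that add atoms: methanesulfonyl chloride, CS(=O)(=O)Cl (mesyl group of 15); lithium chloride, [Li+].[Cl-]
Why: Sulfonylation followed by SN2 displacement with chloride at a primary benzylic-type carbon under buffered conditions, which avoids strong acid that could cleave the vinylogous benzyl ester and gives a chloride free of protic or phosphorus by-products for the metalation.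

Step 10
Reactants: 16 4-(benzyloxy)-3-(chloromethyl)-6-ethyl-5-methyl-2H-pyran-2-one
Product: 17 [(4-benzyloxy-6-ethyl-5-methyl-2-oxo-2H-pyran-3-yl)methyl]zinc chloride (LiCl-complexed THF solution)
Conditions: Zn dust (2 equiv; activated with BrCH2CH2Br 5 mol %, TMSCl 1 mol %), LiCl (2 equiv), THF, 0 → 25 °C; decanted and titrated with I2
Reagents that add atoms: zinc, [Zn]
Why: LiCl-promoted direct insertion of zinc into a benzylic-type C–Cl bond, where the chloride is preferred to the bromide because its lower reactivity suppresses Wurtz dimerisation, LiCl keeps the metal surface clean by solubilising the organozinc, and lactone, enol ether and benzyl ether are tolerated.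

Step 11
Reactants: 6 (R)-1-[2,4,6-tris(benzyloxy)-3,5-dibromophenyl]-2-methylbutan-1-one; 17 [(4-benzyloxy-6-ethyl-5-methyl-2-oxo-2H-pyran-3-yl)methyl]zinc chloride (3 equiv)
Product: 18 penta-O-benzyl ether of the target, (R)-3,3'-{[2,4,6-tris(benzyloxy)-5-(2-methylbutanoyl)-1,3-phenylene]bis(methylene)}bis[4-(benzyloxy)-6-ethyl-5-methyl-2H-pyran-2-one]
Conditions: Pd(OAc)2 (5 mol %), SPhos (10 mol %), THF, slow addition of 17, 25 → 55 °C
Reagents that add atoms: none
Why: This is a Negishi sp2–sp3 cross-coupling run twice on one ring: ligated Pd(0) inserts into a C–Br bond of 6, the CH2 group of 17 passes from zinc to palladium, and reductive elimination forms the aryl C3–CH2 bond and then the C5–CH2 bond. The closest known reaction type is the palladium/dialkylbiarylphosphine-catalysed coupling of LiCl-complexed benzylic and heterobenzylic zinc chlorides with ortho-substituted aryl bromides. No ring is closed and no stereocentre is formed; the (R)-centre next to the ketone is a spectator and is safe because the medium contains no base and the twisted 2,6-disubstituted ketone is inert to the soft zinc reagent. The selectivity needed is complete twofold substitution at C3 and C5 without protodebromination, and it is secured by the substrate (halogen only on these two carbons, every other ring position blocked) together with an excess of 17. The bulky, electron-rich ligand speeds oxidative addition at the electron-rich carbons flanked by two benzyloxy groups and forces fast reductive elimination, and the Pd–CH2 intermediate has no β-hydrogen to lose. Slow addition of 17 limits its homocoupling, and the absence of carbonate or carboxylate base shuts off C–H arylation of the neighbouring benzyl groups.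

Step 12
Reactants: 18 penta-O-benzyl ether of the target
Product: 19 target, (R)-3,3'-{[2,4,6-trihydroxy-5-(2-methylbutanoyl)-1,3-phenylene]bis(methylene)}bis(6-ethyl-4-hydroxy-5-methyl-2H-pyran-2-one)
Conditions: H2 (1 atm), 10 % Pd/C, EtOAc/EtOH, rt; stopped when uptake ends
Reagents that add atoms: none
Why: Heterogeneous catalytic hydrogenolysis should cleave all five benzylic C–O bonds under neutral conditions, while the fully substituted pyrone C=C bonds, the chelated aryl ketone and the Ar–CH2–pyrone C–C bonds resist 1 atm of hydrogen and neither bridge scrambling nor α-epimerisation is triggered.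

Compound list
1 | (R)-2-methylbutanoic acid | CC[C@@H](C)C(=O)O | starting material
2 | phloroglucinol | Oc1cc(O)cc(O)c1 | starting material
3 | (R)-2-methylbutanoyl chloride | CC[C@@H](C)C(=O)Cl | intermediate
4 | (R)-2-methyl-1-(2,4,6-trihydroxyphenyl)butan-1-one | CC[C@@H](C)C(=O)c1c(O)cc(O)cc1O | intermediate
5 | (R)-1-(3,5-dibromo-2,4,6-trihydroxyphenyl)-2-methylbutan-1-one | CC[C@@H](C)C(=O)c1c(O)c(Br)c(O)c(Br)c1O | intermediate
6 | (R)-1-[2,4,6-tris(benzyloxy)-3,5-dibromophenyl]-2-methylbutan-1-one | CC[C@@H](C)C(=O)c1c(OCc2ccccc2)c(Br)c(OCc2ccccc2)c(Br)c1OCc1ccccc1 | intermediate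
7 | 3-pentanone | CCC(=O)CC | starting material
8 | 3-(trimethylsilyloxy)pent-2-ene (E/Z mixture) | CC=C(CC)O[Si](C)(C)C | intermediate
9 | malonyl dichloride | O=C(Cl)CC(Cl)=O | starting material
10 | 6-ethyl-4-hydroxy-5-methyl-2H-pyran-2-one | CCc1oc(=O)cc(O)c1C | intermediate
11 | 4-(benzyloxy)-6-ethyl-5-methyl-2H-pyran-2-one | CCc1oc(=O)cc(OCc2ccccc2)c1C | intermediate
12 | 4-(benzyloxy)-3-bromo-6-ethyl-5-methyl-2H-pyran-2-one | CCc1oc(=O)c(Br)c(OCc2ccccc2)c1C | intermediate
13 | (tributylstannyl)methanol | OC[Sn](CCCC)(CCCC)CCCC | starting material
14 | 4-(benzyloxy)-6-ethyl-3-(hydroxymethyl)-5-methyl-2H-pyran-2-one | CCc1oc(=O)c(CO)c(OCc2ccccc2)c1C | intermediate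
15 | [4-(benzyloxy)-6-ethyl-5-methyl-2-oxo-2H-pyran-3-yl]methyl methanesulfonate | CCc1oc(=O)c(COS(C)(=O)=O)c(OCc2ccccc2)c1C | intermediate
16 | 4-(benzyloxy)-3-(chloromethyl)-6-ethyl-5-methyl-2H-pyran-2-one | CCc1oc(=O)c(CCl)c(OCc2ccccc2)c1C | intermediate
17 | [(4-benzyloxy-6-ethyl-5-methyl-2-oxo-2H-pyran-3-yl)methyl]zinc chloride | CCc1oc(=O)c(C[Zn]Cl)c(OCc2ccccc2)c1C | intermediate
18 | penta-O-benzyl ether of the target, (R) | CCc1oc(=O)c(Cc2c(OCc3ccccc3)c(Cc3c(OCc4ccccc4)c(C)c(CC)oc3=O)c(OCc3ccccc3)c(C(=O)[C@H](C)CC)c2OCc2ccccc2)c(OCc2ccccc2)c1C | intermediate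
19 | CNP0174567.1, (R) | CCc1oc(=O)c(Cc2c(O)c(Cc3c(O)c(C)c(CC)oc3=O)c(O)c(C(=O)[C@H](C)CC)c2O)c(O)c1C | target

Total step count: 12. Longest linear sequence: 9 steps (steps 4–12, from 3-pentanone).

Steps most likely to fail

Step 11. Oxidative addition at the crowded, electron-rich C–Br carbons may be slow. The zinc reagent could then be used up by homocoupling or protonation, the reaction could stall after the first arm, or the aryl–palladium intermediate could be reduced. The fallback makes the same two bonds in the classical polarity. It sets out from 4, with 10 as partner, and comes back at 19. Compound 4 would be aminomethylated twice with aqueous formaldehyde and dimethylamine in EtOH (Mannich reaction). This should give (R)-1-{3,5-bis[(dimethylamino)methyl]-2,4,6-trihydroxyphenyl}-2-methylbutan-1-one F1. Heating this bis-Mannich base with an excess of 10 in dioxane should release the amine stepwise. Each o-quinone methide so formed would be trapped at the nucleophilic C3 of 10.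

Step 10. Wurtz-type dimerisation at the zinc surface, or zinc-salt-assisted ionisation of the chloride with loss of the neighbouring benzyl group, may erode the reagent. The fallback replaces zinc by boron. It sets out from 16 and comes back at 18. Palladium-catalysed Miyaura borylation of the benzylic chloride (B2pin2, KOAc, Pd(dba)2/tris(4-methoxyphenyl)phosphine, toluene, 50 °C) should give 4-(benzyloxy)-6-ethyl-5-methyl-3-[(4,4,5,5-tetramethyl-1,3,2-dioxaborolan-2-yl)methyl]-2H-pyran-2-one F2, a storable nucleophile. It would then be joined twice to 6 by sp2–sp3 Suzuki–Miyaura coupling (Pd(OAc)2/SPhos, K3PO4, toluene/water). The base is kept mild for the sake of the α-stereocentre.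

Step 8. Transmetallation at the hindered C3–Pd centre may be slow, and butyl transfer or protodestannylation of the stannane may compete. The fallback brings in the C3 carbon as an aldehyde before the benzyl ether. It sets out from 10 and comes back at 14. Vilsmeier–Haack chloroformylation (POCl3, DMF) should give 4-chloro-6-ethyl-5-methyl-2-oxo-2H-pyran-3-carbaldehyde F3. Addition–elimination with benzyl alcohol and K2CO3 should then give 4-(benzyloxy)-6-ethyl-5-methyl-2-oxo-2H-pyran-3-carbaldehyde F4. Luche reduction (NaBH4, CeCl3, MeOH, 0 °C) should reduce the aldehyde in the 1,2-sense.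

Further compounds
F1 | step 11 | (R)-1-{3,5-bis[(dimethylamino)methyl]-2,4,6-trihydroxyphenyl}-2-methylbutan-1-one | CC[C@@H](C)C(=O)c1c(O)c(CN(C)C)c(O)c(CN(C)C)c1O
F2 | step 10 | 4-(benzyloxy)-6-ethyl-5-methyl-3-[(4,4,5,5-tetramethyl-1,3,2-dioxaborolan-2-yl)methyl]-2H-pyran-2-one | CCc1oc(=O)c(CB2OC(C)(C)C(C)(C)O2)c(OCc2ccccc2)c1C
F3 | step 8 | 4-chloro-6-ethyl-5-methyl-2-oxo-2H-pyran-3-carbaldehyde | CCc1oc(=O)c(C=O)c(Cl)c1C
F4 | step 8 | 4-(benzyloxy)-6-ethyl-5-methyl-2-oxo-2H-pyran-3-carbaldehyde | CCc1oc(=O)c(C=O)c(OCc2ccccc2)c1C
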